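**Plan**

1. Ring cut: the quinone is opened at C1–C6. C1(=O), C2(Me), C3(H) and C4(=O) are the four carbons of a 4-hydroxy-2-methylcyclobut-2-enone; C5 and C6 are the two carbons of an alkyne whose far end carries C1′ of the side chain.
2. Enabling feature: C1=O lies between the two substituted carbons (C2–Me, C6–CH2R) and C4=O between two CH (C3, C5). A strained 4-alkynyl-4-hydroxycyclobutenone with Me on C2 and H on C3 gives exactly this pattern when it opens at C1–C4 and recloses on the distal alkyne carbon.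
3. Four-membered ring: from diisopropyl squarate. An isopropoxy group on C3 steers the acetylide to the correct carbonyl and is then exchanged for H by hydride addition and acid transposition.
4. Chain cuts (side chain numbered C1′ at the ring to C16′): C1′–C(sp) by allylic bromide plus ethynyl Grignard, C5′–C6′ by B-alkyl Suzuki coupling, C6′=C7′ by methylalumination of an alkyne, C8′–C9′ by propargylation of epoxynerol triflate.
5. Stereochemistry and order: C10′/C11′ come from Sharpless epoxidation of nerol (L-(+)-tartrate) and invertive acid hydration at C11′; the E-alkenes come from syn-carboalumination and an E-configured C6 enynol. Forward: right half (steps 1–6), union (7–8), alkyne (9–10), four-ring (11–13), ring expansion (14), deprotection (15).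

Key step: step 14

Assumption: the carbinol carbon made in step 12 forms as both epimers; this is without consequence because it becomes the C4 carbonyl in step 14.

**Step 1**
Reactants: 1 nerol [(2Z)-3,7-dimethylocta-2,6-dien-1-ol]
Product: 2 (2S,3R)-2,3-epoxynerol
Conditions: Ti(OiPr)4 (cat.), L-(+)-diethyl tartrate (cat.), t-BuOOH, 4 Å MS, CH2Cl2, −20 °C
Reagents that add atoms: tert-butyl hydroperoxide, CC(C)(C)OO
Why: Sharpless asymmetric epoxidation acts only on the allylic alkene; the L-(+)-tartrate catalyst should deliver oxygen to the face that gives the (2S,3R) cis-epoxide, setting C10′ (S, final) and C11′ (R, inverted in step 4).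

**Step 2**
Reactants: 2 (2S,3R)-2,3-epoxynerol; 3 1-(trimethylsilyl)propyne
Product: 6 trimethyl{4-[(2S,3R)-3-methyl-3-(4-methylpent-3-enyl)oxiran-2-yl]but-1-ynyl}silane, via 3-lithio-1-(trimethylsilyl)propyne 4 (not isolated), via epoxynerol triflate 5 (not isolated)
Conditions: 2, n-BuLi, Et2O, −78 °C; Tf2O, −78 °C; then 4 (from 3, n-BuLi, THF, −78 → 0 °C), −78 → −30 °C
Reagents that add atoms: none
Why: SN2 alkylation of the propargylic carbon of the silyl-capped propargyl anion by the primary triflate should form C8′–C9′; the silyl group suppresses allenyl attack and the trisubstituted epoxide is inert at this temperature.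

**Step 3**
Reactants: 6 TMS-alkynyl epoxide
Product: 7 (2S,3R)-2-(but-3-ynyl)-3-methyl-3-(4-methylpent-3-enyl)oxirane (cis-epoxide, CH carbon S, quaternary carbon R)
Conditions: K2CO3 (cat.), MeOH, rt
Reagents that add atoms: none
Why: Base-catalysed methanolysis of the alkynyl–silicon bond (protodesilylation); the hindered epoxide does not open under methanolic carbonate.

**Step 4**
Reactants: 7 alkynyl cis-epoxide
Product: 8 (5S,6S)-6,10-dimethylundec-9-en-1-yne-5,6-diol
Conditions: 3% aq HClO4, THF, 0 °C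
Reagents that add atoms: water, O
Why: Acid-catalysed epoxide hydration; water attacks the protonated epoxide at the tertiary carbon C11′ from the back (borderline SN2), inverting it (R→S) while C10′ (S) keeps its C–O bond, which should give the (10′S,11′S) diol.

**Step 5**
Reactants: 8 alkynyl diol
Product: 9 (4S,5S)-5-(but-3-ynyl)-2,2,4-trimethyl-4-(4-methylpent-3-enyl)-1,3-dioxolane
Conditions: 2,2-dimethoxypropane, PPTS (cat.), CH2Cl2, rt
Reagents that add atoms: 2,2-dimethoxypropane, COC(C)(C)OC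
Why: Acid-catalysed transketalisation protects the secondary/tertiary diol as its isopropylidene acetal without touching either stereocentre.

**Step 6**
Reactants: 9 alkynyl acetonide
Product: 11 (4S,5S)-5-[(3E)-4-iodo-3-methylbut-3-enyl]-2,2,4-trimethyl-4-(4-methylpent-3-enyl)-1,3-dioxolane, via (E)-alkenyldimethylalane 10 (not isolated)
Conditions: Me3Al, Cp2ZrCl2 (20 mol %), CH2Cl2, 0 °C → rt; then I2, THF, −30 → 0 °C
Reagents that add atoms: trimethylaluminium, C[Al](C)C; iodine, II
Why: Negishi Zr-catalysed carboalumination adds Me–Al syn across the terminal alkyne with Me on the internal carbon, and iodinolysis with retention should give the E-iodoalkene that fixes the C6′=C7′ geometry.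

**Step 7**
Reactants: 12 (2E)-3-methylpent-2-en-4-yn-1-ol
Product: 13 (2E)-3-methylpenta-2,4-dien-1-ol
Conditions: H2 (1 atm), Lindlar catalyst, quinoline, EtOAc, rt
Reagents that add atoms: none
Why: Lindlar semi-hydrogenation should stop at the vinyl group and leave the existing E-trisubstituted alkene (future C2′=C3′) unchanged.

**Step 8**
Reactants: 13 (2E)-3-methylpenta-2,4-dien-1-ol; 11 E-iodoalkene
Product: 15 (2E,6E)-3,7-dimethyl-9-[(4S,5S)-2,2,5-trimethyl-5-(4-methylpent-3-enyl)-1,3-dioxolan-4-yl]nona-2,6-dien-1-ol, via B-alkyl-9-BBN borinate 14 (not isolated)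
Conditions: 13, 9-BBN (2.2 eq), THF, 0 °C → rt; then 11, PdCl2(dppf) (5 mol %), AsPh3, Cs2CO3, DMF/H2O, rt
Reagents that add atoms: none
Why: One equivalent of 9-BBN caps the hydroxyl and the second hydroborates the terminal vinyl carbon of the diene; B-alkyl Suzuki–Miyaura coupling should then form C5′–C6′ with retention of both alkene geometries.

**Step 9**
Reactants: 15 C20 allylic alcohol acetonide
Product: 16 (4S,5S)-4-[(3E,7E)-9-bromo-3,7-dimethylnona-3,7-dienyl]-2,2,5-trimethyl-5-(4-methylpent-3-enyl)-1,3-dioxolane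
Conditions: CBr4, PPh3, CH2Cl2, 0 °C
Reagents that add atoms: carbon tetrabromide, BrC(Br)(Br)Br
Why: Appel bromination converts the primary allylic alcohol under neutral conditions, so the acetonide and alkene geometries should survive.

**Step 10**
Reactants: 16 C20 allylic bromide acetonide
Product: 17 (4S,5S)-4-[(3E,7E)-3,7-dimethylundeca-3,7-dien-10-ynyl]-2,2,5-trimethyl-5-(4-methylpent-3-enyl)-1,3-dioxolane
Conditions: HC≡CMgBr (excess), CuCl (cat.), THF, 0 → 50 °C
Reagents that add atoms: ethynylmagnesium bromide, C#C[Mg]Br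
Why: Copper(I)-catalysed coupling of an alkynyl Grignard reagent with a primary allylic bromide should occur at the unhindered α-carbon and give the skipped (1,4-)enyne.

**Step 11**
Reactants: 18 diisopropyl squarate (3,4-diisopropoxycyclobut-3-ene-1,2-dione)
Product: 21 3-isopropoxy-4-methylcyclobut-3-ene-1,2-dione, via lithium alkoxide adduct 19 (not isolated), via trifluoroacetate ester 20 (not isolated)
Conditions: MeLi, THF, −78 °C; then (CF3CO)2O, −78 °C; aq NaHCO3 work-up
Reagents that add atoms: methyllithium, [Li]C; water, O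
Why: 1,2-Addition of methyllithium to one squarate carbonyl, then ionisation of the trifluoroacetate to an alkoxy-stabilised allyl cation and hydrolysis with loss of isopropanol, the standard squarate addition–rearrangement.

**Step 12**
Reactants: 17 skipped enyne; 21 3-isopropoxy-4-methylcyclobut-3-ene-1,2-dione
Product: 23 4-hydroxy-3-isopropoxy-2-methyl-4-{(4E,8E)-5,9-dimethyl-11-[(4S,5S)-2,2,5-trimethyl-5-(4-methylpent-3-enyl)-1,3-dioxolan-4-yl]undeca-4,8-dien-1-ynyl}cyclobut-2-en-1-one (both C4 epimers), via lithium acetylide 22 (not isolated)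
Conditions: 17, n-BuLi, THF, −78 °C; then 21, −78 °C; aq NH4Cl at −78 °C
Reagents that add atoms: none
Why: The acetylide adds 1,2 to the ketone-like carbonyl next to the isopropoxy-bearing carbon, the other carbonyl being deactivated as a vinylogous ester; the new carbinol centre is uncontrolled and is erased in step 14.

**Step 13**
Reactants: 23 alkynyl hydroxy isopropoxy cyclobutenone
Product: 25 4-hydroxy-2-methyl-4-{(4E,8E)-5,9-dimethyl-11-[(4S,5S)-2,2,5-trimethyl-5-(4-methylpent-3-enyl)-1,3-dioxolan-4-yl]undeca-4,8-dien-1-ynyl}cyclobut-2-en-1-one (both C4 epimers), via cyclobutenediol 24 (not isolated)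
Conditions: DIBAL-H (2.2 eq), CH2Cl2, −78 °C; then 1 M aq HCl, THF, 0 °C, short contact
Reagents that add atoms: water, O
Why: Stork–Danheiser-type 1,3-carbonyl transposition: hydride adds 1,2 to the vinylogous ester carbonyl, acid ionises the resulting secondary allylic alcohol with help from the enol-ether oxygen, and water capture with loss of isopropanol should put C=O where OiPr was and H on C3.

**Step 14**
Reactants: 25 4-alkynyl-4-hydroxy-2-methylcyclobut-2-en-1-one
Product: 28 2-methyl-6-{(2E,6E)-3,7-dimethyl-9-[(4S,5S)-2,2,5-trimethyl-5-(4-methylpent-3-enyl)-1,3-dioxolan-4-yl]nona-2,6-dienyl}cyclohexa-2,5-diene-1,4-dione, via enynylketene 26 (not isolated), via aryl-phenoxyl diradical 27 (not isolated)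
Conditions: toluene (0.02 M), 110 °C, N2
Reagents that add atoms: none
Why: Heat opens the cyclobutenone by conrotatory 4π electrocyclic cleavage of C1–C4, the hydroxyl on C4 rotating outward so that the alkynyl group lies cis to the ketene in 26. The ketene carbon then bonds to the distal alkyne carbon (a 6-endo closure of the enyne–ketene, related to the Myers–Saito cyclisation), which closes the six-membered ring as diradical 27; transfer of the hydroxyl hydrogen to the aryl radical carbon gives the quinone. The closest known reaction type is the Moore rearrangement of 4-alkynyl-4-hydroxycyclobutenones to 1,4-benzoquinones. No stereocentre is formed, and the epimeric carbinol carbon becomes the C4 carbonyl. The step needs six- over five-membered closure (quinone over 2-alkylidenecyclopentene-1,3-dione), which the CH2 substituent on the alkyne terminus should secure because it does not stabilise the vinyl radical of the five-ring path; the 2,6-pattern is fixed by Me on C2 and H on C3 of the four-membered ring.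

**Step 15**
Reactants: 28 quinone acetonide
Product: 29 2-[(2E,6E,10S,11S)-10,11-dihydroxy-3,7,11,15-tetramethylhexadeca-2,6,14-trienyl]-6-methylcyclohexa-2,5-diene-1,4-dione (target)
Conditions: AcOH/H2O/THF (3:1:1), 45 °C
Reagents that add atoms: none
Why: Mild aqueous acid hydrolysis of the isopropylidene acetal breaks no C–O bond of the diol, so both stereocentres are retained; the quinone and trisubstituted alkenes should tolerate the weak, non-nucleophilic acid.

**Compound list**

1 | nerol, (2Z)-3,7-dimethylocta-2,6-dien-1-ol | CC(C)=CCC/C(C)=C\CO | starting material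
2 | (2S,3R)-2,3-epoxynerol | OC[C@@H]1O[C@]1(C)CCC=C(C)C | intermediate
3 | 1-(trimethylsilyl)propyne | CC#C[Si](C)(C)C | starting material
4 | 3-lithio-1-(trimethylsilyl)propyne | [Li]CC#C[Si](C)(C)C | intermediate
5 | (2S,3R)-epoxynerol triflate | FC(F)(F)S(=O)(=O)OC[C@@H]1O[C@]1(C)CCC=C(C)C | intermediate
6 | trimethyl{4-[(2S,3R)-3-methyl-3-(4-methylpent-3-enyl)oxiran-2-yl]but-1-ynyl}silane | C[Si](C)(C)C#CCC[C@@H]1O[C@]1(C)CCC=C(C)C | intermediate
7 | (2S,3R)-2-(but-3-ynyl)-3-methyl-3-(4-methylpent-3-enyl)oxirane | C#CCC[C@@H]1O[C@]1(C)CCC=C(C)C | intermediate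
8 | (5S,6S)-6,10-dimethylundec-9-en-1-yne-5,6-diol | CC(C)=CCC[C@](C)(O)[C@@H](O)CCC#C | intermediate
9 | (4S,5S)-5-(but-3-ynyl)-2,2,4-trimethyl-4-(4-methylpent-3-enyl)-1,3-dioxolane | CC(C)=CCC[C@]1(C)OC(C)(C)O[C@H]1CCC#C | intermediate
10 | dimethyl{(1E)-2-methyl-4-[(4S,5S)-2,2,5-trimethyl-5-(4-methylpent-3-enyl)-1,3-dioxolan-4-yl]but-1-enyl}alane | CC(C)=CCC[C@]1(C)OC(C)(C)O[C@H]1CC/C(C)=C/[Al](C)C | intermediate
11 | (4S,5S)-5-[(3E)-4-iodo-3-methylbut-3-enyl]-2,2,4-trimethyl-4-(4-methylpent-3-enyl)-1,3-dioxolane | CC(C)=CCC[C@]1(C)OC(C)(C)O[C@H]1CC/C(C)=C/I | intermediate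
12 | (2E)-3-methylpent-2-en-4-yn-1-ol | C#C/C(C)=C/CO | starting material
13 | (2E)-3-methylpenta-2,4-dien-1-ol | C=C/C(C)=C/CO | intermediate
14 | 9-{(3E)-3-methyl-5-[(9-borabicyclo[3.3.1]nonan-9-yl)oxy]pent-3-enyl}-9-borabicyclo[3.3.1]nonane | O(B1C2CCCC1CCC2)C/C=C(C)/CCB1C2CCCC1CCC2 | intermediate
15 | (2E,6E)-3,7-dimethyl-9-[(4S,5S)-2,2,5-trimethyl-5-(4-methylpent-3-enyl)-1,3-dioxolan-4-yl]nona-2,6-dien-1-ol | CC(C)=CCC[C@]1(C)OC(C)(C)O[C@H]1CC/C(C)=C/CC/C(C)=C/CO | intermediate
16 | (4S,5S)-4-[(3E,7E)-9-bromo-3,7-dimethylnona-3,7-dienyl]-2,2,5-trimethyl-5-(4-methylpent-3-enyl)-1,3-dioxolane | CC(C)=CCC[C@]1(C)OC(C)(C)O[C@H]1CC/C(C)=C/CC/C(C)=C/CBr | intermediate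
17 | (4S,5S)-4-[(3E,7E)-3,7-dimethylundeca-3,7-dien-10-ynyl]-2,2,5-trimethyl-5-(4-methylpent-3-enyl)-1,3-dioxolane | CC(C)=CCC[C@]1(C)OC(C)(C)O[C@H]1CC/C(C)=C/CC/C(C)=C/CC#C | intermediate
18 | diisopropyl squarate, 3,4-diisopropoxycyclobut-3-ene-1,2-dione | CC(C)OC1=C(OC(C)C)C(=O)C1=O | starting material
19 | lithium 2,3-diisopropoxy-1-methyl-4-oxocyclobut-2-en-1-olate | CC(C)OC1=C(OC(C)C)C(C)([O-])C1=O.[Li+] | intermediate
20 | 2,3-diisopropoxy-1-methyl-4-oxocyclobut-2-enyl trifluoroacetate | CC(C)OC1=C(OC(C)C)C(C)(OC(=O)C(F)(F)F)C1=O | intermediate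
21 | 3-isopropoxy-4-methylcyclobut-3-ene-1,2-dione | CC1=C(OC(C)C)C(=O)C1=O | intermediate
22 | lithium acetylide of 17 | CC(C)=CCC[C@]1(C)OC(C)(C)O[C@H]1CC/C(C)=C/CC/C(C)=C/CC#C[Li] | intermediate
23 | 4-hydroxy-3-isopropoxy-2-methyl-4-{(4E,8E)-5,9-dimethyl-11-[(4S,5S)-2,2,5-trimethyl-5-(4-methylpent-3-enyl)-1,3-dioxolan-4-yl]undeca-4,8-dien-1-ynyl}cyclobut-2-en-1-one, both C4 epimers | CC(C)=CCC[C@]1(C)OC(C)(C)O[C@H]1CC/C(C)=C/CC/C(C)=C/CC#CC1(O)C(OC(C)C)=C(C)C1=O | intermediate
24 | 3-isopropoxy-2-methyl-4-(same alkynyl group)cyclobut-2-ene-1,4-diol, diastereomer mixture | CC(C)=CCC[C@]1(C)OC(C)(C)O[C@H]1CC/C(C)=C/CC/C(C)=C/CC#CC1(O)C(OC(C)C)=C(C)C1O | intermediate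
25 | 4-hydroxy-2-methyl-4-{(4E,8E)-5,9-dimethyl-11-[(4S,5S)-2,2,5-trimethyl-5-(4-methylpent-3-enyl)-1,3-dioxolan-4-yl]undeca-4,8-dien-1-ynyl}cyclobut-2-en-1-one, both C4 epimers | CC(C)=CCC[C@]1(C)OC(C)(C)O[C@H]1CC/C(C)=C/CC/C(C)=C/CC#CC1(O)C=C(C)C1=O | intermediate
26 | enynylketene: 4-hydroxy-2-methyl-hexa-1,3-dien-5-yn-1-one with the chain on C6, alkynyl cis to the ketene carbon | CC(C)=CCC[C@]1(C)OC(C)(C)O[C@H]1CC/C(C)=C/CC/C(C)=C/CC#C/C(O)=C\C(C)=C=O | intermediate
27 | 4-hydroxy-2-methyl-6-(chain)phenoxyl radical with an aryl σ-radical at C5 | CC(C)=CCC[C@]1(C)OC(C)(C)O[C@H]1CC/C(C)=C/CC/C(C)=C/Cc1[c]c(O)cc(C)c1[O] | intermediate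
28 | 2-methyl-6-{(2E,6E)-3,7-dimethyl-9-[(4S,5S)-2,2,5-trimethyl-5-(4-methylpent-3-enyl)-1,3-dioxolan-4-yl]nona-2,6-dienyl}cyclohexa-2,5-diene-1,4-dione | CC(C)=CCC[C@]1(C)OC(C)(C)O[C@H]1CC/C(C)=C/CC/C(C)=C/CC1=CC(=O)C=C(C)C1=O | intermediate
29 | 2-[(2E,6E,10S,11S)-10,11-dihydroxy-3,7,11,15-tetramethylhexadeca-2,6,14-trienyl]-6-methylcyclohexa-2,5-diene-1,4-dione | CC(C)=CCC[C@](C)(O)[C@@H](O)CC/C(C)=C/CC/C(C)=C/CC1=CC(=O)C=C(C)C1=O | target

**Totals**

Total step count: 15. Longest linear sequence: 13 steps (1 → 29 through steps 1–6, 8–10 and 12–15).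

**Steps most likely to fail**

Step 13. The hydride may over-reduce or add in conjugate fashion, and the acid may ionise the propargylic carbinol or open the strained hydroxy-enone faster than the allylic transposition, so the isopropoxy group stays or the four-membered ring is lost. Fallback: setting out from bromide 16, sodium 2-methylphenoxide (2-methylphenol, NaH, toluene, rt) would be C-allylated at the free ortho position to give 2-methyl-6-{(2E,6E)-3,7-dimethyl-9-[(4S,5S)-2,2,5-trimethyl-5-(4-methylpent-3-enyl)-1,3-dioxolan-4-yl]nona-2,6-dienyl}phenol F1. Oxidation of this 2,6-disubstituted phenol at the free para position (Co(salen), O2, DMF) should give the quinone acetonide and rejoin the route at 28. This gives up the ring expansion but uses only known arene chemistry.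

Step 4. Water may attack the secondary carbon in part, or the protonated epoxide may ionise to a free tertiary cation; both erode the configuration at C10′/C11′, and the cation can be captured by the neighbouring trisubstituted alkene. Fallback: setting out from nerol 1, Sharpless epoxidation with D-(−)-diethyl tartrate would give (2R,3S)-2,3-epoxynerol F2. Payne rearrangement with trapping of the terminal epoxide by dimethylsulfonium methylide (Me3S+ I−, n-BuLi, THF) inverts the secondary carbon cleanly and should give (3S,4S)-4,8-dimethylnona-1,7-diene-3,4-diol F3. Acetonide formation would give (4S,5S)-2,2,4-trimethyl-4-(4-methylpent-3-enyl)-5-vinyl-1,3-dioxolane F4. Hydroboration–oxidation of the vinyl group (9-BBN; NaOH, H2O2) would give 2-[(4S,5S)-2,2,5-trimethyl-5-(4-methylpent-3-enyl)-1,3-dioxolan-4-yl]ethanol F5, and I2/PPh3/imidazole would give (4S,5S)-4-(2-iodoethyl)-2,2,5-trimethyl-5-(4-methylpent-3-enyl)-1,3-dioxolane F6. Alkylation of lithium acetylide–ethylenediamine in DMSO rejoins the route at 9.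

Step 14. The enynylketene may partition toward five-membered closure, and the diradical may abstract hydrogen intermolecularly or oligomerise. Fallback: setting out from alkyne 17, hydrozirconation–iodination (Cp2Zr(H)Cl; I2) would give (4S,5S)-4-[(3E,7E,10E)-11-iodo-3,7-dimethylundeca-3,7,10-trienyl]-2,2,5-trimethyl-5-(4-methylpent-3-enyl)-1,3-dioxolane F7. Iodine–lithium exchange (t-BuLi, Et2O, −78 °C) and addition to 21 would give 4-hydroxy-3-isopropoxy-2-methyl-4-[(1E,4E,8E)-trienyl]cyclobut-2-en-1-one F8. The same DIBAL-H/acid transposition would give 4-hydroxy-2-methyl-4-[(1E,4E,8E)-trienyl]cyclobut-2-en-1-one F9. Thermolysis (toluene or xylene, 110–140 °C) now runs by ring opening and closed-shell 6π electrocyclisation of a dienylketene, with no diradical, to the 2-methyl-6-(chain)benzene-1,4-diol F10. Oxidation with Ag2O rejoins the route at 28.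

**Further compounds**

F1 | step 13 | 2-methyl-6-{(2E,6E)-3,7-dimethyl-9-[(4S,5S)-2,2,5-trimethyl-5-(4-methylpent-3-enyl)-1,3-dioxolan-4-yl]nona-2,6-dienyl}phenol | CC(C)=CCC[C@]1(C)OC(C)(C)O[C@H]1CC/C(C)=C/CC/C(C)=C/Cc1cccc(C)c1O
F2 | step 4 | (2R,3S)-2,3-epoxynerol | OC[C@H]1O[C@@]1(C)CCC=C(C)C
F3 | step 4 | (3S,4S)-4,8-dimethylnona-1,7-diene-3,4-diol | CC(C)=CCC[C@](C)(O)[C@@H](O)C=C
F4 | step 4 | (4S,5S)-2,2,4-trimethyl-4-(4-methylpent-3-enyl)-5-vinyl-1,3-dioxolane | CC(C)=CCC[C@]1(C)OC(C)(C)O[C@H]1C=C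
F5 | step 4 | 2-[(4S,5S)-2,2,5-trimethyl-5-(4-methylpent-3-enyl)-1,3-dioxolan-4-yl]ethanol | CC(C)=CCC[C@]1(C)OC(C)(C)O[C@H]1CCO
F6 | step 4 | (4S,5S)-4-(2-iodoethyl)-2,2,5-trimethyl-5-(4-methylpent-3-enyl)-1,3-dioxolane | CC(C)=CCC[C@]1(C)OC(C)(C)O[C@H]1CCI
F7 | step 14 | (4S,5S)-4-[(3E,7E,10E)-11-iodo-3,7-dimethylundeca-3,7,10-trienyl]-2,2,5-trimethyl-5-(4-methylpent-3-enyl)-1,3-dioxolane | CC(C)=CCC[C@]1(C)OC(C)(C)O[C@H]1CC/C(C)=C/CC/C(C)=C/C/C=C/I
F8 | step 14 | 4-hydroxy-3-isopropoxy-2-methyl-4-{(1E,4E,8E)-5,9-dimethyl-11-[(4S,5S)-2,2,5-trimethyl-5-(4-methylpent-3-enyl)-1,3-dioxolan-4-yl]undeca-1,4,8-trienyl}cyclobut-2-en-1-one | CC(C)=CCC[C@]1(C)OC(C)(C)O[C@H]1CC/C(C)=C/CC/C(C)=C/C/C=C/C1(O)C(OC(C)C)=C(C)C1=O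
F9 | step 14 | 4-hydroxy-2-methyl-4-{(1E,4E,8E)-5,9-dimethyl-11-[(4S,5S)-2,2,5-trimethyl-5-(4-methylpent-3-enyl)-1,3-dioxolan-4-yl]undeca-1,4,8-trienyl}cyclobut-2-en-1-one | CC(C)=CCC[C@]1(C)OC(C)(C)O[C@H]1CC/C(C)=C/CC/C(C)=C/C/C=C/C1(O)C=C(C)C1=O
F10 | step 14 | 2-methyl-6-{(2E,6E)-3,7-dimethyl-9-[(4S,5S)-2,2,5-trimethyl-5-(4-methylpent-3-enyl)-1,3-dioxolan-4-yl]nona-2,6-dienyl}benzene-1,4-diol | CC(C)=CCC[C@]1(C)OC(C)(C)O[C@H]1CC/C(C)=C/CC/C(C)=C/Cc1cc(O)cc(C)c1O
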